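The constants are invented; no experiment stands behind them.

Before I repeat this run I want to know how much of the X charged ends as X.G at the end of each flask, and whether X.G or G.X.G then stands higher.

    X + G → X.G (k1 = 0.015 L mol⁻¹ s⁻¹)
    G + X.G → G.X.G (k2 = 0.0061 L mol⁻¹ s⁻¹)
    G ⇌ E, rate k3*([G] - [E]/K3) per volume of the first phase (K3 = 1.9, k3 = 5.9 × 10⁻⁴ s⁻¹)
    X + X.G ⇌ X.X.G, settled at all times (K4 = 48 L mol⁻¹)
    X.G → Z (k5 = 3.2 × 10⁻⁷ s⁻¹)

the same everywhere: X 0.30 M; time 2.0 h; volume of the second phase over the first 0.50
- north-west: E 0.900 equiv
- east: E 1.80 equiv

- in percentages every species weighs as the X in it: one X.X.G counts as two
- for X.G the X.X.G is counted in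
- in the second phase: E; everything else is in the first
- charges count per volume of the first phase; a concentration in a rate is the amount of a species over the volume of its own phase; every rate counts per litre of the first phase
- in an amount of X.G, one X.X.G counts as one X.G
- run time (north-west): 2.0 h

- which of the two there is more of at the end, north-west (X.G / G.X.G)
- which of the two there is more of at the end, east (X.G / G.X.G)
- amount of X.G at the end, in percent of the X charged, north-west
- amount of X.G at the end, in percent of the X charged, east

I write a for free X, p for free X.G and u for X.X.G, each as a fraction of the X charged, so that X.G counts as p + u. On the fastest rung the balance holds at every moment, u = h·a·p, where the hold number h is the balance constant times the X charged, 14.4. At the start, with a near one, X.X.G is the resting state of X.G, and the free form is 6.49% of X.G; as a falls, that share grows.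

Next comes G. In north-west it meets X with a half-life of 2.6 min, shorter than the 18.6 min in which E crosses when G is taken away at once, so the transfer paces the start. On that reckoning nearly all of E has crossed by 2.0 h. The slowest rung is the turning of X.G into Z, with a half-life of 25 d, far longer than the run, so I drop it.

What I freeze is a ratio. Both additions are first order in G, so G cancels between them, and their selectivity factor is 2.46. The transfer sets how far along its path the flask has come, not the path. X.G stops growing where the additions run level, at p = 2.46·a. Since a, p and two u add up to the charge when G.X.G is still zero, this gives a = 0.0969. I call 57.1% the crest, the fraction of the charge in X.G where the two additions run level with G.X.G counted as zero. Since G.X.G does form, north-west should stop below the crest with X.G ahead. East should go past it with G.X.G ahead, though how far is beyond this reckoning.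

The forecast gives X.G ahead at 49% in north-west and G.X.G ahead with 32% of X.G in east, holding that “X.X.G holds most of the X.G pool away from the second addition until free X runs low”.

North-west ends with 14.7% of G.X.G and 50.9% of X.G, and that X.G is 6.2 percentage points under the crest. East ends with 27.8% and 60.7%. For a neighbour of east charged with 0.075 M of X, the hold number falls to 3.60. With a = 0.159, the crest rises to 61.6%, higher than in east. That neighbour ends with 46.9% of X.G, 34.7% of G.X.G and 7.93% of its X still free.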